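The route disconnects the dihydropyran ring of the chromane (O1–C2–C3–C4–C4a–C8a) between C3 and C4. C4 is benzylic on the catechol-derived ring and C3 is the methylene next to the quaternary ether carbon C2, so both can be carried as terminal alkene carbons: a styrene on C4a and a vinyl group on C2 of an aryl tert-alkyl ether. The C2 configuration is set beforehand by palladium-catalysed asymmetric etherification. One pot of ring-closing metathesis and hydrogenation then delivers the saturated C3–C4 bond and the ring. The side-chain diene, the boronic acid and the flavanone (rhodium-catalysed conjugate addition to a 6-prenylchromone) follow.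

Key step: step 3

Assumption: the sense of induction of the two chiral catalysts is taken from the usual models for these ligand families ((R,R)-diphosphine in step 2 giving the S ether, (S)-bisphosphine in step 13 giving the 2S flavanone); if either proves opposite, the antipodal ligand is used and nothing else changes.

Step 1
Reactants: 1 5-bromo-2-hydroxy-3-methoxybenzaldehyde
Product: 2 4-bromo-2-ethenyl-6-methoxyphenol
Conditions: Ph3PCH3Br (2.5 equiv), KOtBu (2.5 equiv), THF, 0 °C to rt
Reagents that add atoms: methyltriphenylphosphonium bromide, C[P+](c1ccccc1)(c1ccccc1)c1ccccc1.[Br-]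
Why: Wittig methylenation in which the excess non-stabilised ylide first forms the phenoxide and then converts the formyl group into the styrenyl CH=CH2 group whose inner carbon becomes C4, the aryl bromide and methyl ether being inert.

Step 2
Reactants: 2 4-bromo-2-ethenyl-6-methoxyphenol; 3 2-methyl-2-vinyloxirane (racemic)
Product: 4 (2S)-2-(4-bromo-2-ethenyl-6-methoxyphenoxy)-2-methylbut-3-en-1-ol
Conditions: Pd2(dba)3·CHCl3 (1.5 mol%), (1R,2R)-N,N'-bis[2-(diphenylphosphino)benzoyl]cyclohexane-1,2-diamine (4.5 mol%), 3 (1.3 equiv), CH2Cl2, rt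
Reagents that add atoms: none
Why: Palladium-catalysed asymmetric allylic etherification run as a dynamic kinetic asymmetric transformation, in which zerovalent palladium opens racemic 3 to interconverting π-allyl alkoxide complexes, the alkoxide deprotonates phenol 2 and delivers it to the proximal fully substituted allyl terminus, and the chiral diphosphine pocket selects the face so that the quaternary ether carbon (future C2) is formed as S.

Step 3
Reactants: 4 (2S)-2-(4-bromo-2-ethenyl-6-methoxyphenoxy)-2-methylbut-3-en-1-ol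
Product: 6 [(2S)-6-bromo-8-methoxy-2-methyl-3,4-dihydro-2H-chromen-2-yl]methanol, via 2H-chromene 5 (not isolated)
Conditions: RuCl2(=CHPh)(PCy3)(H2IMes) (second-generation Grubbs catalyst, 5 mol%), ClCH2CH2Cl (0.01 M), 50 °C; then H2 (7 bar), 70 °C, same pot
Reagents that add atoms: none
Why: The ruthenium alkylidene engages one of the two terminal alkenes of 4, and a [2+2] cycloaddition/cycloreversion sequence through a ruthenacyclobutane joins the styrenyl carbon (C4) to the vinyl carbon (C3) with loss of ethene to give 2H-chromene 5, after which hydrogen converts the ruthenium residue into hydride species that saturate the new cis-disubstituted C3=C4 bond in the same pot. The closest known reaction types are the ring-closing olefin metathesis of 2-vinylaryl allyl ethers to 2H-chromenes and tandem ring-closing metathesis–hydrogenation. The six-membered pyran ring is closed by metathesis between two sp2 termini held ortho to each other on the arene, a geometry that favours cyclisation over oligomerisation at high dilution. No stereocentre is created: the quaternary C2 from step 2 carries no hydrogen and lies outside the reacting π-systems, so it is carried through unchanged. The step needs chemoselectivity among alkenes and tolerance of the aryl bromide, and both are secured because 4 contains only the two alkenes that must react (diene and prenyl groups come later) and the neutral ruthenium hydride does not cleave the C–Br bond.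

Step 4
Reactants: 6 [(2S)-6-bromo-8-methoxy-2-methyl-3,4-dihydro-2H-chromen-2-yl]methanol
Product: 7 (2S)-6-bromo-2-(hydroxymethyl)-2-methyl-3,4-dihydro-2H-chromen-8-ol
Conditions: NaSEt (5 equiv), DMF, 110 °C; then 1 M aq HCl
Reagents that add atoms: none
Why: Nucleophilic (SN2) demethylation of the aryl methyl ether by ethanethiolate, which can attack only the methyl carbon because the other ether carbon (C2) is tertiary, so the chromane ring and its stereocentre are untouched.

Step 5
Reactants: 7 (2S)-6-bromo-2-(hydroxymethyl)-2-methyl-3,4-dihydro-2H-chromen-8-ol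
Product: 8 [(2S)-6-bromo-8-{[tert-butyl(dimethyl)silyl]oxy}-2-methyl-3,4-dihydro-2H-chromen-2-yl]methanol
Conditions: TBSCl (1.1 equiv), Et3N (1.5 equiv), CH2Cl2, 0 °C
Reagents that add atoms: tert-butyldimethylsilyl chloride, CC(C)(C)[Si](C)(C)Cl
Why: Chemoselective O-silylation of the more acidic phenol through its ammonium phenoxide, the neopentyl-type primary alcohol not being silylated in the absence of a nucleophilic catalyst.

Step 6
Reactants: 8 [(2S)-6-bromo-8-{[tert-butyl(dimethyl)silyl]oxy}-2-methyl-3,4-dihydro-2H-chromen-2-yl]methanol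
Product: 9 (2S)-6-bromo-8-{[tert-butyl(dimethyl)silyl]oxy}-2-methyl-3,4-dihydro-2H-chromene-2-carbaldehyde
Conditions: Dess–Martin periodinane (1.3 equiv), CH2Cl2, 0 °C to rt
Reagents that add atoms: none
Why: Dess–Martin oxidation of the primary alcohol to an aldehyde that has no α-hydrogen and therefore cannot epimerise at C2.

Step 7
Reactants: 9 (2S)-6-bromo-8-{[tert-butyl(dimethyl)silyl]oxy}-2-methyl-3,4-dihydro-2H-chromene-2-carbaldehyde
Product: 10 {[(2S)-6-bromo-2-methyl-2-[(1E)-4-methylpenta-1,3-dien-1-yl]-3,4-dihydro-2H-chromen-8-yl]oxy}(tert-butyl)dimethylsilane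
Conditions: diethyl (3-methylbut-2-en-1-yl)phosphonate (1.5 equiv), n-BuLi (1.4 equiv), THF/DMPU, −78 °C; then 9, −78 °C to rt
Reagents that add atoms: diethyl (3-methylbut-2-en-1-yl)phosphonate, CCOP(=O)(CC=C(C)C)OCC
Why: Horner–Wadsworth–Emmons olefination with an allylic phosphonate anion that adds through its α-carbon and eliminates under thermodynamic control, the bulky quaternary C2 reinforcing the E geometry of the new C=C bond of the 4-methylpenta-1,3-dienyl chain.

Step 8
Reactants: 10 {[(2S)-6-bromo-2-methyl-2-[(1E)-4-methylpenta-1,3-dien-1-yl]-3,4-dihydro-2H-chromen-8-yl]oxy}(tert-butyl)dimethylsilane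
Product: 13 {(2S)-8-{[tert-butyl(dimethyl)silyl]oxy}-2-methyl-2-[(1E)-4-methylpenta-1,3-dien-1-yl]-3,4-dihydro-2H-chromen-6-yl}boronic acid, via aryllithium 11 (not isolated), via lithium triisopropoxyborate 12 (not isolated)
Conditions: n-BuLi (1.1 equiv), THF, −78 °C; B(OiPr)3 (1.5 equiv), −78 to 0 °C; AcOH (1.1 equiv), H2O, 0 °C
Reagents that add atoms: triisopropyl borate, CC(C)OB(OC(C)C)OC(C)C; water, O
Why: Bromine–lithium exchange at −78 °C, which is faster than any addition of the alkyllithium to the diene, followed by borate trapping and mild hydrolysis of the ate complex to the arylboronic acid.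

Step 9
Reactants: 14 5,7-dihydroxy-4H-chromen-4-one
Product: 15 5-hydroxy-7-{[tri(propan-2-yl)silyl]oxy}-4H-chromen-4-one
Conditions: TIPSCl (1.1 equiv), imidazole (2.2 equiv), DMF, 0 °C to rt
Reagents that add atoms: triisopropylsilyl chloride, CC(C)[Si](Cl)(C(C)C)C(C)C
Why: Regioselective silylation of the free, acidic 7-OH, the 5-OH being locked in a hydrogen bond to the C4 carbonyl and unreactive towards the bulky chlorosilane.

Step 10
Reactants: 15 5-hydroxy-7-{[tri(propan-2-yl)silyl]oxy}-4H-chromen-4-one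
Product: 16 5-hydroxy-6-iodo-7-{[tri(propan-2-yl)silyl]oxy}-4H-chromen-4-one
Conditions: BnMe3N ICl2 (1.05 equiv), CaCO3 (1.5 equiv), CH2Cl2/MeOH, rt
Reagents that add atoms: benzyltrimethylammonium dichloroiodate, C[N+](C)(C)Cc1ccccc1.Cl[I-]Cl
Why: Electrophilic aromatic iodination directed ortho to the free chelated 5-hydroxyl group, which places iodine at C6 of ring A, with CaCO3 scavenging the HCl formed.

Step 11
Reactants: 16 5-hydroxy-6-iodo-7-{[tri(propan-2-yl)silyl]oxy}-4H-chromen-4-one
Product: 17 5-hydroxy-6-(3-methylbut-2-en-1-yl)-7-{[tri(propan-2-yl)silyl]oxy}-4H-chromen-4-one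
Conditions: tributyl(3-methylbut-2-en-1-yl)stannane (1.5 equiv), Pd(PPh3)4 (10 mol%), DMF, 90 °C
Reagents that add atoms: tributyl(3-methylbut-2-en-1-yl)stannane, CCCC[Sn](CCCC)(CCCC)CC=C(C)C
Why: Stille cross-coupling in which oxidative addition of the aryl iodide to zerovalent palladium, transmetalation of the allylstannane and reductive elimination at the less substituted allyl terminus install the linear prenyl group at C6 under neutral conditions that spare the silyl ether.

Step 12
Reactants: 17 5-hydroxy-6-(3-methylbut-2-en-1-yl)-7-{[tri(propan-2-yl)silyl]oxy}-4H-chromen-4-one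
Product: 18 5-{[tert-butyl(dimethyl)silyl]oxy}-6-(3-methylbut-2-en-1-yl)-7-{[tri(propan-2-yl)silyl]oxy}-4H-chromen-4-one
Conditions: TBSOTf (1.5 equiv), 2,6-lutidine (3 equiv), CH2Cl2, 0 °C to rt; aq NaHCO3 work-up
Reagents that add atoms: tert-butyldimethylsilyl trifluoromethanesulfonate, CC(C)(C)[Si](C)(C)OS(=O)(=O)C(F)(F)F
Why: Silylation of the hindered hydrogen-bonded 5-OH with the silyl triflate, which removes the β-hydroxy-enone chelating site before the rhodium step, any O-silylated pyrylium formed at the carbonyl reverting on aqueous work-up.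

Step 13
Reactants: 13 {(2S)-8-{[tert-butyl(dimethyl)silyl]oxy}-2-methyl-2-[(1E)-4-methylpenta-1,3-dien-1-yl]-3,4-dihydro-2H-chromen-6-yl}boronic acid; 18 5-{[tert-butyl(dimethyl)silyl]oxy}-6-(3-methylbut-2-en-1-yl)-7-{[tri(propan-2-yl)silyl]oxy}-4H-chromen-4-one
Product: 19 (2S)-2-{(2S)-8-{[tert-butyl(dimethyl)silyl]oxy}-2-methyl-2-[(1E)-4-methylpenta-1,3-dien-1-yl]-3,4-dihydro-2H-chromen-6-yl}-5-{[tert-butyl(dimethyl)silyl]oxy}-6-(3-methylbut-2-en-1-yl)-7-{[tri(propan-2-yl)silyl]oxy}-2,3-dihydro-4H-chromen-4-one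
Conditions: [RhCl(C2H4)2]2 (2.5 mol%), (S)-6,6'-dimethoxy-2,2'-bis[bis(3,4,5-trifluorophenyl)phosphino]-1,1'-biphenyl (5.5 mol%), aq KOH (10 mol%), 13 (1.5 equiv), toluene/H2O 10:1, 30 °C
Reagents that add atoms: none
Why: Rhodium-catalysed asymmetric conjugate addition of an arylboronic acid to a chromone (Hayashi–Miyaura reaction), in which the aryl–rhodium species formed by transmetalation inserts the C2=C3 bond on the face dictated by the (S)-bisphosphine and hydrolysis of the oxa-π-allyl releases the flavanone with C2 as S while the remote chromane centre is unaffected.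

Step 14
Reactants: 19 (2S)-2-{(2S)-8-{[tert-butyl(dimethyl)silyl]oxy}-2-methyl-2-[(1E)-4-methylpenta-1,3-dien-1-yl]-3,4-dihydro-2H-chromen-6-yl}-5-{[tert-butyl(dimethyl)silyl]oxy}-6-(3-methylbut-2-en-1-yl)-7-{[tri(propan-2-yl)silyl]oxy}-2,3-dihydro-4H-chromen-4-one
Product: 20 (2S)-5,7-dihydroxy-2-{(2S)-8-hydroxy-2-methyl-2-[(1E)-4-methylpenta-1,3-dien-1-yl]-3,4-dihydro-2H-chromen-6-yl}-6-(3-methylbut-2-en-1-yl)-2,3-dihydro-4H-chromen-4-one (target)
Conditions: TBAF (4 equiv), AcOH (4 equiv), THF, 0 °C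
Reagents that add atoms: none
Why: Fluoride-mediated cleavage of the three aryl silyl ethers under acetic acid buffering, which avoids both the phenoxide-triggered retro-oxa-Michael opening that would racemise the flavanone and any strong acid that could ionise the tertiary dienyl ether or cyclise the prenyl group.

Compound list
1 | 5-bromo-2-hydroxy-3-methoxybenzaldehyde | COc1cc(Br)cc(C=O)c1O | starting material
2 | 4-bromo-2-ethenyl-6-methoxyphenol | COc1cc(Br)cc(C=C)c1O | intermediate
3 | 2-methyl-2-vinyloxirane (racemic) | CC1(C=C)CO1 | starting material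
4 | (2S)-2-(4-bromo-2-ethenyl-6-methoxyphenoxy)-2-methylbut-3-en-1-ol | OC[C@](C)(C=C)Oc1c(C=C)cc(Br)cc1OC | intermediate
5 | [(2S)-6-bromo-8-methoxy-2-methyl-2H-chromen-2-yl]methanol | OC[C@]1(C)C=Cc2cc(Br)cc(OC)c2O1 | intermediate
6 | [(2S)-6-bromo-8-methoxy-2-methyl-3,4-dihydro-2H-chromen-2-yl]methanol | OC[C@]1(C)CCc2cc(Br)cc(OC)c2O1 | intermediate
7 | (2S)-6-bromo-2-(hydroxymethyl)-2-methyl-3,4-dihydro-2H-chromen-8-ol | OC[C@]1(C)CCc2cc(Br)cc(O)c2O1 | intermediate
8 | [(2S)-6-bromo-8-{[tert-butyl(dimethyl)silyl]oxy}-2-methyl-3,4-dihydro-2H-chromen-2-yl]methanol | OC[C@]1(C)CCc2cc(Br)cc(O[Si](C)(C)C(C)(C)C)c2O1 | intermediate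
9 | (2S)-6-bromo-8-{[tert-butyl(dimethyl)silyl]oxy}-2-methyl-3,4-dihydro-2H-chromene-2-carbaldehyde | O=C[C@]1(C)CCc2cc(Br)cc(O[Si](C)(C)C(C)(C)C)c2O1 | intermediate
10 | {[(2S)-6-bromo-2-methyl-2-[(1E)-4-methylpenta-1,3-dien-1-yl]-3,4-dihydro-2H-chromen-8-yl]oxy}(tert-butyl)dimethylsilane | CC(C)=C/C=C/[C@]1(C)CCc2cc(Br)cc(O[Si](C)(C)C(C)(C)C)c2O1 | intermediate
11 | aryllithium from 10 (6-lithio compound) | CC(C)=C/C=C/[C@]1(C)CCc2cc([Li])cc(O[Si](C)(C)C(C)(C)C)c2O1 | intermediate
12 | lithium aryl(triisopropoxy)borate from 11 | CC(C)=C/C=C/[C@]1(C)CCc2cc([B-](OC(C)C)(OC(C)C)OC(C)C)cc(O[Si](C)(C)C(C)(C)C)c2O1.[Li+] | intermediate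
13 | {(2S)-8-{[tert-butyl(dimethyl)silyl]oxy}-2-methyl-2-[(1E)-4-methylpenta-1,3-dien-1-yl]-3,4-dihydro-2H-chromen-6-yl}boronic acid | CC(C)=C/C=C/[C@]1(C)CCc2cc(B(O)O)cc(O[Si](C)(C)C(C)(C)C)c2O1 | intermediate
14 | 5,7-dihydroxy-4H-chromen-4-one | O=c1ccoc2cc(O)cc(O)c12 | starting material
15 | 5-hydroxy-7-{[tri(propan-2-yl)silyl]oxy}-4H-chromen-4-one | O=c1ccoc2cc(O[Si](C(C)C)(C(C)C)C(C)C)cc(O)c12 | intermediate
16 | 5-hydroxy-6-iodo-7-{[tri(propan-2-yl)silyl]oxy}-4H-chromen-4-one | O=c1ccoc2cc(O[Si](C(C)C)(C(C)C)C(C)C)c(I)c(O)c12 | intermediate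
17 | 5-hydroxy-6-(3-methylbut-2-en-1-yl)-7-{[tri(propan-2-yl)silyl]oxy}-4H-chromen-4-one | CC(C)=CCc1c(O[Si](C(C)C)(C(C)C)C(C)C)cc2occc(=O)c2c1O | intermediate
18 | 5-{[tert-butyl(dimethyl)silyl]oxy}-6-(3-methylbut-2-en-1-yl)-7-{[tri(propan-2-yl)silyl]oxy}-4H-chromen-4-one | CC(C)=CCc1c(O[Si](C(C)C)(C(C)C)C(C)C)cc2occc(=O)c2c1O[Si](C)(C)C(C)(C)C | intermediate
19 | tris-silyl-protected flavanone (product of step 13) | CC(C)=C/C=C/[C@]1(C)CCc2cc([C@@H]3CC(=O)c4c(cc(O[Si](C(C)C)(C(C)C)C(C)C)c(CC=C(C)C)c4O[Si](C)(C)C(C)(C)C)O3)cc(O[Si](C)(C)C(C)(C)C)c2O1 | intermediate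
20 | (2S)-5,7-dihydroxy-2-{(2S)-8-hydroxy-2-methyl-2-[(1E)-4-methylpenta-1,3-dien-1-yl]-3,4-dihydro-2H-chromen-6-yl}-6-(3-methylbut-2-en-1-yl)-2,3-dihydro-4H-chromen-4-one | CC(C)=C/C=C/[C@]1(C)CCc2cc([C@@H]3CC(=O)c4c(cc(O)c(CC=C(C)C)c4O)O3)cc(O)c2O1 | target

Total step count: 14. Longest linear sequence: 10 steps (steps 1 to 8, then 13 and 14); steps 9 to 12 form the second branch.

Steps most likely to fail

Step 13. The conjugated diene of 13 may bind monovalent rhodium and stall transmetalation and insertion, so that protodeboronation of the electron-rich boronic acid outpaces addition to the electron-rich chromone. The fallback builds the diene only after the conjugate addition and sets out from 8. Double lithiation (n-BuLi, 2.2 equiv, THF, −78 °C), trapping with B(OiPr)3 and mild hydrolysis would give {(2S)-8-{[tert-butyl(dimethyl)silyl]oxy}-2-(hydroxymethyl)-2-methyl-3,4-dihydro-2H-chromen-6-yl}boronic acid F1. The rhodium-catalysed addition of F1 to 18 under the conditions of step 13, now without a diene present, would give the flavanone primary alcohol F2. Dess–Martin oxidation would give the flavanone aldehyde F3. Takai olefination (CrCl2, CHI3, THF, 0 °C), which tolerates the ketone, would give the (E)-vinyl iodide F4. Stille coupling of F4 with tributyl(2-methylprop-1-en-1-yl)stannane (Pd2(dba)3, AsPh3, DMF, rt) would complete the diene under neutral conditions and come back to the route at 19.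

Step 2. The doubly ortho-substituted phenol may attack the unsubstituted allyl terminus or react slowly, and re-ionisation of the product by zerovalent palladium may erode the enantiopurity. The fallback sets the stereocentre by enzymatic desymmetrisation and sets out from 2. O-Alkylation with diethyl 2-bromo-2-methylmalonate (Cs2CO3, DMF, 60 °C) would give diethyl 2-(4-bromo-2-ethenyl-6-methoxyphenoxy)-2-methylpropanedioate F5. Reduction with LiAlH4 (THF, 0 °C) would give the prochiral 2-(4-bromo-2-ethenyl-6-methoxyphenoxy)-2-methylpropane-1,3-diol F6. Lipase-catalysed acetylation with vinyl acetate, with the enzyme chosen for the required sense, would give (2S)-2-(4-bromo-2-ethenyl-6-methoxyphenoxy)-3-hydroxy-2-methylpropyl acetate F7. Dess–Martin oxidation would give (2R)-2-(4-bromo-2-ethenyl-6-methoxyphenoxy)-2-methyl-3-oxopropyl acetate F8, which cannot epimerise. Wittig methylenation (Ph3PCH3Br, KOtBu, THF, 0 °C) would give (2S)-2-(4-bromo-2-ethenyl-6-methoxyphenoxy)-2-methylbut-3-en-1-yl acetate F9. Methanolysis of the acetate (K2CO3, MeOH, 0 °C) would come back to the route at 4.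

Step 11. Oxidative addition and transmetalation at the iodide flanked by two oxygen substituents may be sluggish, leading to protodeiodination or to allyl transposition during prenyl transfer. The fallback replaces cross-coupling by a sigmatropic route and sets out from 15. Palladium-catalysed O-alkylation of the 5-hydroxyl with methyl 2-methylbut-3-en-2-yl carbonate (Pd(PPh3)4, THF, rt) would give 5-[(2-methylbut-3-en-2-yl)oxy]-7-{[tri(propan-2-yl)silyl]oxy}-4H-chromen-4-one F10. Aromatic Claisen rearrangement of F10 (toluene, 110 °C, or catalytic Eu(fod)3), which can only reach C6 from O5 and delivers the linear prenyl group, would come back to the route at 17.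

Further compounds
F1 | step 13 | {(2S)-8-{[tert-butyl(dimethyl)silyl]oxy}-2-(hydroxymethyl)-2-methyl-3,4-dihydro-2H-chromen-6-yl}boronic acid | OC[C@]1(C)CCc2cc(B(O)O)cc(O[Si](C)(C)C(C)(C)C)c2O1
F2 | step 13 | (2S)-5-{[tert-butyl(dimethyl)silyl]oxy}-2-[(2S)-8-{[tert-butyl(dimethyl)silyl]oxy}-2-(hydroxymethyl)-2-methyl-3,4-dihydro-2H-chromen-6-yl]-6-(3-methylbut-2-en-1-yl)-7-{[tri(propan-2-yl)silyl]oxy}-2,3-dihydro-4H-chromen-4-one | OC[C@]1(C)CCc2cc([C@@H]3CC(=O)c4c(cc(O[Si](C(C)C)(C(C)C)C(C)C)c(CC=C(C)C)c4O[Si](C)(C)C(C)(C)C)O3)cc(O[Si](C)(C)C(C)(C)C)c2O1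
F3 | step 13 | (2S)-8-{[tert-butyl(dimethyl)silyl]oxy}-6-[(2S)-5-{[tert-butyl(dimethyl)silyl]oxy}-6-(3-methylbut-2-en-1-yl)-4-oxo-7-{[tri(propan-2-yl)silyl]oxy}-3,4-dihydro-2H-chromen-2-yl]-2-methyl-3,4-dihydro-2H-chromene-2-carbaldehyde | O=C[C@]1(C)CCc2cc([C@@H]3CC(=O)c4c(cc(O[Si](C(C)C)(C(C)C)C(C)C)c(CC=C(C)C)c4O[Si](C)(C)C(C)(C)C)O3)cc(O[Si](C)(C)C(C)(C)C)c2O1
F4 | step 13 | (2S)-5-{[tert-butyl(dimethyl)silyl]oxy}-2-{(2S)-8-{[tert-butyl(dimethyl)silyl]oxy}-2-[(E)-2-iodoethenyl]-2-methyl-3,4-dihydro-2H-chromen-6-yl}-6-(3-methylbut-2-en-1-yl)-7-{[tri(propan-2-yl)silyl]oxy}-2,3-dihydro-4H-chromen-4-one | I/C=C/[C@]1(C)CCc2cc([C@@H]3CC(=O)c4c(cc(O[Si](C(C)C)(C(C)C)C(C)C)c(CC=C(C)C)c4O[Si](C)(C)C(C)(C)C)O3)cc(O[Si](C)(C)C(C)(C)C)c2O1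
F5 | step 2 | diethyl 2-(4-bromo-2-ethenyl-6-methoxyphenoxy)-2-methylpropanedioate | CCOC(=O)C(C)(Oc1c(C=C)cc(Br)cc1OC)C(=O)OCC
F6 | step 2 | 2-(4-bromo-2-ethenyl-6-methoxyphenoxy)-2-methylpropane-1,3-diol | OCC(C)(CO)Oc1c(C=C)cc(Br)cc1OC
F7 | step 2 | (2S)-2-(4-bromo-2-ethenyl-6-methoxyphenoxy)-3-hydroxy-2-methylpropyl acetate | CC(=O)OC[C@](C)(CO)Oc1c(C=C)cc(Br)cc1OC
F8 | step 2 | (2R)-2-(4-bromo-2-ethenyl-6-methoxyphenoxy)-2-methyl-3-oxopropyl acetate | CC(=O)OC[C@](C)(C=O)Oc1c(C=C)cc(Br)cc1OC
F9 | step 2 | (2S)-2-(4-bromo-2-ethenyl-6-methoxyphenoxy)-2-methylbut-3-en-1-yl acetate | CC(=O)OC[C@](C)(C=C)Oc1c(C=C)cc(Br)cc1OC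
F10 | step 11 | 5-[(2-methylbut-3-en-2-yl)oxy]-7-{[tri(propan-2-yl)silyl]oxy}-4H-chromen-4-one | C=CC(C)(C)Oc1cc(O[Si](C(C)C)(C(C)C)C(C)C)cc2occc(=O)c12
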